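**Plan**

- Retrosynthetic cuts, in order: the two gallate esters, the top C4–middle C8 bond, the bottom O1–C8a bond (opening ring C of the bottom unit), the middle C4–bottom C8 bond.
- Forward: a C8-brominated, C4-activated middle unit from (−)-epicatechin is arylated at C4 by an open-chain (seco) bottom unit that carries fluorine where C8a will be. Ring C of the bottom unit is then closed by the C2 alkoxide displacing that fluoride. The middle C8–Li then adds to a top 4-ketone and the carbinol is reduced; deallylation, double galloylation and hydrogenolysis finish the route.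
- Enabling feature: ring A of the bottom unit is a phloroglucinol ring. C8a lies between C8 and C4a, and its two other oxygens (C5, C7) are meta to it, so a fluorine at C8a can be displaced by the C2 oxygen. Because ring C is closed at O1–C8a, neither C2 nor C3 is touched, and the 2,3-cis pattern is simply a syn 1,2-diol derivative of an open chain.
- Before closure the small fluorine leaves the neighbouring C8 as the accessible arene position for the interflavan bond; the other free position, C6, lies between two benzyloxy groups.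
- Stereochemistry: top and middle C2/C3 come from (−)-epicatechin; bottom C3 from (R)-trityl glycidyl ether and bottom C2 from a chelation-controlled aryl Grignard addition; middle C4 (β) from attack anti to the 3-O/2-aryl face; top C4 (α) from hydride delivery anti to the same face.

Key step: step 15

Remark: the configuration is read from the SMILES as 2R,3R in all three units, with the top C4–aryl bond cis to the top 3-hydroxyl and the middle C4–aryl bond trans to the middle 3-O-gallate.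

**Route**

Step 1
Reactants: 1 (−)-epicatechin; 2 benzyl bromide
Product: 3 5,7,3',4'-tetra-O-benzyl-(−)-epicatechin
Conditions: BnBr, K2CO3, DMF, 0 °C → rt
Reagents that add atoms: benzyl bromide 2, BrCc1ccccc1
Why: Williamson etherification with K2CO3 alkylates the four phenols and leaves the secondary alcohol free; no stereocentre is touched.

Step 2
Reactants: 3 5,7,3',4'-tetra-O-benzyl-(−)-epicatechin; 2 benzyl bromide
Product: 4 3,5,7,3',4'-penta-O-benzyl-(−)-epicatechin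
Conditions: NaH, BnBr, Bu4NI (cat.), DMF, 0 °C → rt
Reagents that add atoms: benzyl bromide 2, BrCc1ccccc1
Why: Williamson benzylation of the secondary alkoxide gives an ether that falls only in the final hydrogenolysis, so the top 3-oxygen stays masked while the other two are galloylated.

Step 3
Reactants: 4 3,5,7,3',4'-penta-O-benzyl-(−)-epicatechin; 5 water
Product: 6 3,5,7,3',4'-penta-O-benzyl-4β-hydroxy-(−)-epicatechin
Conditions: DDQ, CH2Cl2–H2O, rt
Reagents that add atoms: water 5, O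
Why: DDQ abstracts hydride from C4 (benzylic oxidation; the cation is stabilised by the ring A ethers) and water should add anti to the 3-benzyloxy group; the C4 configuration is irrelevant because it is oxidised next.

Step 4
Reactants: 6 3,5,7,3',4'-penta-O-benzyl-4β-hydroxy-(−)-epicatechin
Product: 7 (2R,3S)-3,5,7-tris(benzyloxy)-2-[3,4-bis(benzyloxy)phenyl]chroman-4-one (2,3-cis top ketone)
Conditions: Dess–Martin periodinane, NaHCO3, CH2Cl2, 0 °C → rt
Reagents that add atoms: none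
Why: Dess–Martin oxidation of the benzylic alcohol under buffered conditions should give the ketone without epimerising the adjacent C3.

Step 5
Reactants: 3 5,7,3',4'-tetra-O-benzyl-(−)-epicatechin; 8 N-bromosuccinimide
Product: 9 5,7,3',4'-tetra-O-benzyl-8-bromo-(−)-epicatechin
Conditions: NBS, CH2Cl2, −78 °C → rt
Reagents that add atoms: N-bromosuccinimide 8, O=C1CCC(=O)N1Br
Why: Electrophilic aromatic bromination of ring A should go to C8, flanked by O1 and one benzyloxy group, in preference to C6 between two benzyloxy groups.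

Step 6
Reactants: 9 5,7,3',4'-tetra-O-benzyl-8-bromo-(−)-epicatechin; 10 allyl bromide
Product: 11 3-O-allyl-5,7,3',4'-tetra-O-benzyl-8-bromo-(−)-epicatechin
Conditions: NaH, allyl bromide, DMF, 0 °C → rt
Reagents that add atoms: allyl bromide 10, C=CCBr
Why: Williamson allylation installs a 3-O group that tolerates DDQ, Lewis acid, KH, t-BuLi and CF3CO2H and can later be removed without touching benzyl ethers.

Step 7
Reactants: 11 3-O-allyl-5,7,3',4'-tetra-O-benzyl-8-bromo-(−)-epicatechin; 12 2-ethoxyethanol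
Product: 13 3-O-allyl-5,7,3',4'-tetra-O-benzyl-8-bromo-4β-(2-ethoxyethoxy)-(−)-epicatechin (middle electrophile)
Conditions: DDQ, 2-ethoxyethanol, CH2Cl2, rt
Reagents that add atoms: 2-ethoxyethanol 12, CCOCCO
Why: DDQ benzylic oxidation at C4 and capture of the cation by the alcohol anti to the 3-allyloxy group install the 4β leaving group, while the C8 bromine caps the nucleophilic arene position against self-condensation.

Step 8
Reactants: 14 1,3,5-trifluorobenzene; 15 benzyl alcohol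
Product: 16 1,3-bis(benzyloxy)-5-fluorobenzene
Conditions: NaH, BnOH (2.1 equiv), DMF, 0 → 80 °C
Reagents that add atoms: benzyl alcohol 15, OCc1ccccc1
Why: Two successive SNAr displacements of fluoride by benzyloxide; the third is slower, so the monofluoride should be isolable.

Step 9
Reactants: 16 1,3-bis(benzyloxy)-5-fluorobenzene; 17 (R)-trityl glycidyl ether
Product: 19 (2R)-1-[2,4-bis(benzyloxy)-6-fluorophenyl]-3-(trityloxy)propan-2-ol, via aryllithium 18 (not isolated)
Conditions: n-BuLi, THF, −78 °C; then 17, BF3·OEt2, −78 °C; then H2O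
Reagents that add atoms: (R)-trityl glycidyl ether 17, C(c1ccccc1)(c1ccccc1)(c1ccccc1)OC[C@H]1CO1
Why: Directed ortho-lithiation should occur at the most acidic C–H, between F and OBn, and the aryllithium opens the BF3-activated epoxide at its CH2 end (SN2), so the stereocentre of the glycidyl ether is carried over unchanged.

Step 10
Reactants: 19 (2R)-1-[2,4-bis(benzyloxy)-6-fluorophenyl]-3-(trityloxy)propan-2-ol; 10 allyl bromide
Product: 20 (2R)-2-(allyloxy)-1-[2,4-bis(benzyloxy)-6-fluorophenyl]-3-(trityloxy)propane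
Conditions: NaH added to 19 and excess allyl bromide, THF–DMF, 0 °C
Reagents that add atoms: allyl bromide 10, C=CCBr
Why: Williamson allylation at 0 °C should be much faster than attack of the alkoxide on the non-activated fluoroarene, and the trityl group cannot migrate.

Step 11
Reactants: 20 (2R)-2-(allyloxy)-1-[2,4-bis(benzyloxy)-6-fluorophenyl]-3-(trityloxy)propane
Product: 21 (2R)-2-(allyloxy)-3-[2,4-bis(benzyloxy)-6-fluorophenyl]propan-1-ol
Conditions: TsOH·H2O (cat.), MeOH–CH2Cl2, rt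
Reagents that add atoms: none
Why: Acid-catalysed methanolysis of the trityl ether (SN1 through the trityl cation) leaves allyl and benzyl ethers intact.

Step 12
Reactants: 21 (2R)-2-(allyloxy)-3-[2,4-bis(benzyloxy)-6-fluorophenyl]propan-1-ol
Product: 22 (2R)-2-(allyloxy)-3-[2,4-bis(benzyloxy)-6-fluorophenyl]propanal
Conditions: Dess–Martin periodinane, NaHCO3, CH2Cl2, 0 °C → rt; used crude
Reagents that add atoms: none
Why: Buffered Dess–Martin oxidation gives the α-alkoxy aldehyde without epimerisation of the α-carbon.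

Step 13
Reactants: 22 (2R)-2-(allyloxy)-3-[2,4-bis(benzyloxy)-6-fluorophenyl]propanal; 23 4-bromo-1,2-bis(benzyloxy)benzene
Product: 25 (1R,2R)-2-(allyloxy)-1-[3,4-bis(benzyloxy)phenyl]-3-[2,4-bis(benzyloxy)-6-fluorophenyl]propan-1-ol (seco bottom unit), via aryl Grignard reagent 24 (not isolated)
Conditions: 23, Mg, THF, rt; added to 22 and MgBr2·OEt2 in CH2Cl2, −78 °C; then H2O
Reagents that add atoms: [3,4-bis(benzyloxy)phenyl]magnesium bromide 24 (from 23 and Mg), Br[Mg]c1ccc(OCc2ccccc2)c(OCc2ccccc2)c1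
Why: Chelation-controlled Grignard addition (Cram chelate): magnesium bridges the carbonyl and allyloxy oxygens and the aryl group enters on the side of the α-hydrogen, which should give the syn (1R,2R) carbinol that maps onto the 2,3-cis flavan.

Step 14
Reactants: 13 middle electrophile; 25 seco bottom unit
Product: 26 3-O-allyl-5,7,3',4'-tetra-O-benzyl-8-bromo-4β-{4,6-bis(benzyloxy)-2-fluoro-3-[(2R,3R)-2-(allyloxy)-3-[3,4-bis(benzyloxy)phenyl]-3-hydroxypropyl]phenyl}-(−)-epicatechin (seco dimer)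
Conditions: 25 (excess), TMSOTf (cat.), 4 Å molecular sieves, CH2Cl2, −78 → −30 °C; then Et3N
Reagents that add atoms: none
Why: Lewis-acid ionisation of the 4-alkoxy group gives the ring-A-stabilised C4 cation, and Friedel–Crafts attack by the fluoroarene should occur at its position between F and OBn (para to the other OBn, less hindered than the position between two benzyloxy groups) and anti to the 3-allyloxy/2-aryl face, giving the 4β bond.

Step 15
Reactants: 26 seco dimer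
Product: 28 3-O-allyl-5,7,3',4'-tetra-O-benzyl-8-bromoepicatechin-(4β→8)-3-O-allyl-5,7,3',4'-tetra-O-benzylepicatechin, via potassium alkoxide 27 (not isolated)
Conditions: KH (1.0 equiv), 18-crown-6, THF, 0 °C; then DMF, 50 °C
Reagents that add atoms: none
Why: KH converts the benzylic hydroxyl of 26 into potassium alkoxide 27, whose oxygen adds to the fluorine-bearing aryl carbon (the future C8a) to give a Meisenheimer anion that expels fluoride (addition–elimination SNAr). The closest known reaction type is the base-mediated cyclisation of 3-(2-fluoroaryl)propanol alkoxides to chromans, including 3,5-dialkoxy-substituted fluoroarenes on the way to flavan-3-ols. Ring C (the pyran ring) of the bottom unit closes in the 6-exo mode by attack on the ipso carbon of the arene. No stereocentre is formed: the C2–O bond is not broken, so C2 keeps its configuration and the 2,3-cis relation is simply the syn relation of the (1R,2R) chain set in step 13. The step needs attack by the C2 oxygen only and at C8a only: the C3 oxygen is blocked as a non-migrating allyl ether so no five-membered ring can form, fluoride is the only displaceable group on that ring while the bromide of the middle unit has no ortho hydrogen and sits on an electron-rich ring, and the benzyloxy groups at C5 and C7 are meta to C8a so they do not oppose the anionic intermediate. One equivalent of KH is used so that no free base is left to isomerise the allyl ethers once fluoride has gone.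

Step 16
Reactants: 28 closed bromo dimer; 7 top ketone
Product: 30 3,5,7,3',4'-penta-O-benzyl-4-hydroxyepicatechin-(4→8)-3-O-allyl-5,7,3',4'-tetra-O-benzylepicatechin-(4β→8)-3-O-allyl-5,7,3',4'-tetra-O-benzylepicatechin (tertiary carbinol), via aryllithium 29 (not isolated)
Conditions: t-BuLi (2 equiv), THF, −78 °C; then 7, −78 → 0 °C; then H2O
Reagents that add atoms: none
Why: Bromine–lithium exchange at C8 of the middle unit is faster than any deprotonation, and 1,2-addition of the aryllithium to the ketone should occur anti to the 2-aryl/3-benzyloxy face; the carbinol configuration is erased in the next step.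

Step 17
Reactants: 30 tertiary carbinol
Product: 31 3,5,7,3',4'-penta-O-benzylepicatechin-(4α→8)-3-O-allyl-5,7,3',4'-tetra-O-benzylepicatechin-(4β→8)-3-O-allyl-5,7,3',4'-tetra-O-benzylepicatechin
Conditions: Bu3SnH, CF3CO2H, CH2Cl2, 0 °C
Reagents that add atoms: none
Why: Ionic hydrogenation: acid ionises the doubly benzylic tertiary alcohol and Bu3SnH should deliver hydride to the cation from the β face, anti to the α-oriented 2-aryl and 3-benzyloxy groups, so the middle-unit aryl group ends α (3,4-cis).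

Step 18
Reactants: 31 protected trimer
Product: 33 3,5,7,3',4'-penta-O-benzylepicatechin-(4α→8)-5,7,3',4'-tetra-O-benzylepicatechin-(4β→8)-5,7,3',4'-tetra-O-benzylepicatechin (middle and bottom 3-OH free), via bis(prop-1-enyl) ether 32 (not isolated)
Conditions: [Ir(cod)(PMePh2)2]PF6 (cat., activated with H2), THF, rt; then 0.1 M HCl, acetone–H2O, rt
Reagents that add atoms: none
Why: Iridium-hydride-catalysed isomerisation of both allyl ethers to prop-1-enyl ethers followed by mild hydrolysis of these enol ethers frees the two secondary alcohols and leaves every benzyl ether in place.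

Step 19
Reactants: 33 diol; 34 3,4,5-tris(benzyloxy)benzoic acid
Product: 35 perbenzylated derivative of the target
Conditions: 34 (excess), DCC, DMAP, CH2Cl2, rt
Reagents that add atoms: 3,4,5-tris(benzyloxy)benzoic acid 34, OC(=O)c1cc(OCc2ccccc2)c(OCc2ccccc2)c(OCc2ccccc2)c1
Why: Steglich esterification acylates the two free secondary alcohols, while the top 3-oxygen is still a benzyl ether and cannot react.

Step 20
Reactants: 35 perbenzylated bis-gallate
Product: 36 target
Conditions: H2 (1 atm), Pd(OH)2/C, THF–MeOH–H2O, rt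
Reagents that add atoms: none
Why: Hydrogenolysis should cleave all nineteen benzyl ethers (eighteen aryl, one alkyl) while the esters, the pyran C–O bonds and the interflavan bonds stay intact.

**Compound list**

1 | (−)-epicatechin | O[C@@H]1Cc2c(O)cc(O)cc2O[C@@H]1c1ccc(O)c(O)c1 | starting material
2 | benzyl bromide | BrCc1ccccc1 | starting material
3 | 5,7,3',4'-tetra-O-benzyl-(−)-epicatechin | O[C@@H]1Cc2c(OCc5ccccc5)cc(OCc5ccccc5)cc2O[C@@H]1c1ccc(OCc5ccccc5)c(OCc5ccccc5)c1 | intermediate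
4 | 3,5,7,3',4'-penta-O-benzyl-(−)-epicatechin | C(c5ccccc5)O[C@@H]1Cc2c(OCc5ccccc5)cc(OCc5ccccc5)cc2O[C@@H]1c1ccc(OCc5ccccc5)c(OCc5ccccc5)c1 | intermediate
5 | water | O | starting material
6 | 3,5,7,3',4'-penta-O-benzyl-4β-hydroxy-(−)-epicatechin | C(c5ccccc5)O[C@@H]1[C@@H](O)c2c(OCc5ccccc5)cc(OCc5ccccc5)cc2O[C@@H]1c1ccc(OCc5ccccc5)c(OCc5ccccc5)c1 | intermediate
7 | (2R,3S)-3,5,7-tris(benzyloxy)-2-[3,4-bis(benzyloxy)phenyl]chroman-4-one | C(c5ccccc5)O[C@@H]1C(=O)c2c(OCc5ccccc5)cc(OCc5ccccc5)cc2O[C@@H]1c1ccc(OCc5ccccc5)c(OCc5ccccc5)c1 | intermediate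
8 | N-bromosuccinimide | O=C1CCC(=O)N1Br | starting material
9 | 5,7,3',4'-tetra-O-benzyl-8-bromo-(−)-epicatechin | O[C@@H]1Cc2c(OCc5ccccc5)cc(OCc5ccccc5)c(Br)c2O[C@@H]1c1ccc(OCc5ccccc5)c(OCc5ccccc5)c1 | intermediate
10 | allyl bromide | C=CCBr | starting material
11 | 3-O-allyl-5,7,3',4'-tetra-O-benzyl-8-bromo-(−)-epicatechin | C=CCO[C@@H]1Cc2c(OCc5ccccc5)cc(OCc5ccccc5)c(Br)c2O[C@@H]1c1ccc(OCc5ccccc5)c(OCc5ccccc5)c1 | intermediate
12 | 2-ethoxyethanol | CCOCCO | starting material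
13 | 3-O-allyl-5,7,3',4'-tetra-O-benzyl-8-bromo-4β-(2-ethoxyethoxy)-(−)-epicatechin | C=CCO[C@@H]1[C@@H](OCCOCC)c2c(OCc5ccccc5)cc(OCc5ccccc5)c(Br)c2O[C@@H]1c1ccc(OCc5ccccc5)c(OCc5ccccc5)c1 | intermediate
14 | 1,3,5-trifluorobenzene | Fc1cc(F)cc(F)c1 | starting material
15 | benzyl alcohol | OCc1ccccc1 | starting material
16 | 1,3-bis(benzyloxy)-5-fluorobenzene | Fc1cc(OCc2ccccc2)cc(OCc2ccccc2)c1 | intermediate
17 | (R)-trityl glycidyl ether, (2R)-2-[(trityloxy)methyl]oxirane | C(c1ccccc1)(c1ccccc1)(c1ccccc1)OC[C@H]1CO1 | starting material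
18 | [2,4-bis(benzyloxy)-6-fluorophenyl]lithium | [Li]c1c(F)cc(OCc2ccccc2)cc1OCc1ccccc1 | intermediate
19 | (2R)-1-[2,4-bis(benzyloxy)-6-fluorophenyl]-3-(trityloxy)propan-2-ol | C(c1ccccc1)(c1ccccc1)(c1ccccc1)OC[C@H](O)Cc1c(F)cc(OCc2ccccc2)cc1OCc1ccccc1 | intermediate
20 | (2R)-2-(allyloxy)-1-[2,4-bis(benzyloxy)-6-fluorophenyl]-3-(trityloxy)propane | C(c1ccccc1)(c1ccccc1)(c1ccccc1)OC[C@H](OCC=C)Cc1c(F)cc(OCc2ccccc2)cc1OCc1ccccc1 | intermediate
21 | (2R)-2-(allyloxy)-3-[2,4-bis(benzyloxy)-6-fluorophenyl]propan-1-ol | OC[C@H](OCC=C)Cc1c(F)cc(OCc2ccccc2)cc1OCc1ccccc1 | intermediate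
22 | (2R)-2-(allyloxy)-3-[2,4-bis(benzyloxy)-6-fluorophenyl]propanal | O=C[C@H](OCC=C)Cc1c(F)cc(OCc2ccccc2)cc1OCc1ccccc1 | intermediate
23 | 4-bromo-1,2-bis(benzyloxy)benzene | Brc1ccc(OCc2ccccc2)c(OCc2ccccc2)c1 | starting material
24 | [3,4-bis(benzyloxy)phenyl]magnesium bromide | Br[Mg]c1ccc(OCc2ccccc2)c(OCc2ccccc2)c1 | intermediate
25 | (1R,2R)-2-(allyloxy)-1-[3,4-bis(benzyloxy)phenyl]-3-[2,4-bis(benzyloxy)-6-fluorophenyl]propan-1-ol | O[C@H](c1ccc(OCc2ccccc2)c(OCc2ccccc2)c1)[C@H](OCC=C)Cc1c(F)cc(OCc2ccccc2)cc1OCc1ccccc1 | intermediate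
26 | seco dimer (name as in step 14) | C=CCO[C@@H]1[C@@H](c3c(OCc5ccccc5)cc(OCc5ccccc5)c(C[C@@H](OCC=C)[C@H](O)c6ccc(OCc5ccccc5)c(OCc5ccccc5)c6)c3F)c2c(OCc5ccccc5)cc(OCc5ccccc5)c(Br)c2O[C@@H]1c1ccc(OCc5ccccc5)c(OCc5ccccc5)c1 | intermediate
27 | potassium alkoxide of 26 | C=CCO[C@@H]1[C@@H](c3c(OCc5ccccc5)cc(OCc5ccccc5)c(C[C@@H](OCC=C)[C@H]([O-])c6ccc(OCc5ccccc5)c(OCc5ccccc5)c6)c3F)c2c(OCc5ccccc5)cc(OCc5ccccc5)c(Br)c2O[C@@H]1c1ccc(OCc5ccccc5)c(OCc5ccccc5)c1.[K+] | intermediate
28 | 3-O-allyl-5,7,3',4'-tetra-O-benzyl-8-bromoepicatechin-(4β→8)-3-O-allyl-5,7,3',4'-tetra-O-benzylepicatechin | C=CCO[C@@H]1[C@@H](c7c(OCc5ccccc5)cc(OCc5ccccc5)c8c7O[C@H](c6ccc(OCc5ccccc5)c(OCc5ccccc5)c6)[C@H](OCC=C)C8)c2c(OCc5ccccc5)cc(OCc5ccccc5)c(Br)c2O[C@@H]1c1ccc(OCc5ccccc5)c(OCc5ccccc5)c1 | intermediate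
29 | 8-lithio analogue of 28 (Li in place of Br) | C=CCO[C@@H]1[C@@H](c7c(OCc5ccccc5)cc(OCc5ccccc5)c8c7O[C@H](c6ccc(OCc5ccccc5)c(OCc5ccccc5)c6)[C@H](OCC=C)C8)c2c(OCc5ccccc5)cc(OCc5ccccc5)c([Li])c2O[C@@H]1c1ccc(OCc5ccccc5)c(OCc5ccccc5)c1 | intermediate
30 | trimeric tertiary carbinol (top C4: OH α, aryl β) | C=CCO[C@@H]1[C@@H](c7c(OCc5ccccc5)cc(OCc5ccccc5)c8c7O[C@H](c6ccc(OCc5ccccc5)c(OCc5ccccc5)c6)[C@H](OCC=C)C8)c2c(OCc5ccccc5)cc(OCc5ccccc5)c([C@@]3(O)c4c(OCc5ccccc5)cc(OCc5ccccc5)cc4O[C@H](c4ccc(OCc5ccccc5)c(OCc5ccccc5)c4)[C@@H]3OCc5ccccc5)c2O[C@@H]1c1ccc(OCc5ccccc5)c(OCc5ccccc5)c1 | intermediate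
31 | penta-O-benzylepicatechin-(4α→8)-3-O-allyl-tetra-O-benzylepicatechin-(4β→8)-3-O-allyl-tetra-O-benzylepicatechin | C=CCO[C@@H]1[C@@H](c7c(OCc5ccccc5)cc(OCc5ccccc5)c8c7O[C@H](c6ccc(OCc5ccccc5)c(OCc5ccccc5)c6)[C@H](OCC=C)C8)c2c(OCc5ccccc5)cc(OCc5ccccc5)c([C@@H]3c4c(OCc5ccccc5)cc(OCc5ccccc5)cc4O[C@H](c4ccc(OCc5ccccc5)c(OCc5ccccc5)c4)[C@@H]3OCc5ccccc5)c2O[C@@H]1c1ccc(OCc5ccccc5)c(OCc5ccccc5)c1 | intermediate
32 | bis(prop-1-enyl) ether of 33 | CC=CO[C@@H]1[C@@H](c7c(OCc5ccccc5)cc(OCc5ccccc5)c8c7O[C@H](c6ccc(OCc5ccccc5)c(OCc5ccccc5)c6)[C@H](OC=CC)C8)c2c(OCc5ccccc5)cc(OCc5ccccc5)c([C@@H]3c4c(OCc5ccccc5)cc(OCc5ccccc5)cc4O[C@H](c4ccc(OCc5ccccc5)c(OCc5ccccc5)c4)[C@@H]3OCc5ccccc5)c2O[C@@H]1c1ccc(OCc5ccccc5)c(OCc5ccccc5)c1 | intermediate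
33 | penta-O-benzylepicatechin-(4α→8)-tetra-O-benzylepicatechin-(4β→8)-tetra-O-benzylepicatechin (middle and bottom 3-OH free) | O[C@@H]1[C@@H](c7c(OCc5ccccc5)cc(OCc5ccccc5)c8c7O[C@H](c6ccc(OCc5ccccc5)c(OCc5ccccc5)c6)[C@H](O)C8)c2c(OCc5ccccc5)cc(OCc5ccccc5)c([C@@H]3c4c(OCc5ccccc5)cc(OCc5ccccc5)cc4O[C@H](c4ccc(OCc5ccccc5)c(OCc5ccccc5)c4)[C@@H]3OCc5ccccc5)c2O[C@@H]1c1ccc(OCc5ccccc5)c(OCc5ccccc5)c1 | intermediate
34 | 3,4,5-tris(benzyloxy)benzoic acid | OC(=O)c1cc(OCc2ccccc2)c(OCc2ccccc2)c(OCc2ccccc2)c1 | starting material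
35 | perbenzylated bis-gallate (name as in step 19) | O=C(O[C@@H]1[C@@H](c7c(OCc5ccccc5)cc(OCc5ccccc5)c8c7O[C@H](c6ccc(OCc5ccccc5)c(OCc5ccccc5)c6)[C@H](OC(=O)c6cc(OCc5ccccc5)c(OCc5ccccc5)c(OCc5ccccc5)c6)C8)c2c(OCc5ccccc5)cc(OCc5ccccc5)c([C@@H]3c4c(OCc5ccccc5)cc(OCc5ccccc5)cc4O[C@H](c4ccc(OCc5ccccc5)c(OCc5ccccc5)c4)[C@@H]3OCc5ccccc5)c2O[C@@H]1c1ccc(OCc5ccccc5)c(OCc5ccccc5)c1)c1cc(OCc5ccccc5)c(OCc5ccccc5)c(OCc5ccccc5)c1 | intermediate
36 | target | O=C(O[C@@H]1[C@@H](c2c(O)cc(O)c3c2O[C@H](c2ccc(O)c(O)c2)[C@H](OC(=O)c2cc(O)c(O)c(O)c2)C3)c2c(O)cc(O)c([C@@H]3c4c(O)cc(O)cc4O[C@H](c4ccc(O)c(O)c4)[C@@H]3O)c2O[C@@H]1c1ccc(O)c(O)c1)c1cc(O)c(O)c(O)c1 | target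

**Step count and risks**

Total steps: 20. Longest linear sequence: 13 steps (steps 8–20, from 1,3,5-trifluorobenzene).

Steps most likely to fail:

1. Step 14. The fluoroarene of 25 is a weaker nucleophile than a trialkoxyarene. Capture of the C4 cation may therefore be slow and leak to the position between the two benzyloxy groups or to C6 of a second molecule of 13, eroding regiochemical purity. Fallback: the bottom unit is taken as the closed flavan from the chiral pool. The fallback sets out from 3, which is used in excess with 13 and TMSOTf in the classical C8-selective arylation to give 3-O-allyl-5,7,3',4'-tetra-O-benzyl-8-bromoepicatechin-(4β→8)-5,7,3',4'-tetra-O-benzylepicatechin F1. Allylation of its free bottom 3-hydroxyl (NaH, allyl bromide) comes back to the route at 28.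

2. Step 15. Displacement at C8a, flanked by the flavanyl-bearing C8 and by C4a, may be slow. On forcing, the alkoxide may instead isomerise the allyl ethers to propenyl ethers or degrade the substrate. Fallback: ring C is closed before the interflavan bond is made. The fallback sets out from 25, which with KH gives potassium alkoxide F2 and then, by the same fluoride displacement at an unhindered C8a, 3-O-allyl-5,7,3',4'-tetra-O-benzyl-(−)-epicatechin F3. TMSOTf-mediated arylation of 13 by F3 comes back to the route at 28.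

3. Step 17. While the carbinol is ionised, acid may also protonate C8 of the bottom unit and break the middle–bottom 4β→8 bond in competition with hydride transfer. Fallback: the 4α bond is made between monomers, before any 4β bond exists. The fallback sets out from 11. Bromine–lithium exchange (t-BuLi) gives the 8-lithio compound F4, and addition to 7 gives the dimeric tertiary carbinol F5. Bu3SnH/CF3CO2H gives penta-O-benzylepicatechin-(4α→8)-3-O-allyl-tetra-O-benzylepicatechin F6. DDQ with 2-ethoxyethanol gives its 4β-(2-ethoxyethoxy) derivative on the lower unit F7. TMSOTf with excess 25 gives the seco trimer F8, and KH gives potassium alkoxide F9, whose ring closure comes back to the route at 31.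

**Further compounds**

F1 | step 14 | 3-O-allyl-5,7,3',4'-tetra-O-benzyl-8-bromoepicatechin-(4β→8)-5,7,3',4'-tetra-O-benzylepicatechin | C=CCO[C@@H]1[C@@H](c7c(OCc5ccccc5)cc(OCc5ccccc5)c8c7O[C@H](c6ccc(OCc5ccccc5)c(OCc5ccccc5)c6)[C@H](O)C8)c2c(OCc5ccccc5)cc(OCc5ccccc5)c(Br)c2O[C@@H]1c1ccc(OCc5ccccc5)c(OCc5ccccc5)c1
F2 | step 15 | potassium alkoxide of 25 | [O-][C@H](c1ccc(OCc2ccccc2)c(OCc2ccccc2)c1)[C@H](OCC=C)Cc1c(F)cc(OCc2ccccc2)cc1OCc1ccccc1.[K+]
F3 | step 15 | 3-O-allyl-5,7,3',4'-tetra-O-benzyl-(−)-epicatechin | C=CCO[C@@H]1Cc2c(OCc5ccccc5)cc(OCc5ccccc5)cc2O[C@@H]1c1ccc(OCc5ccccc5)c(OCc5ccccc5)c1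
F4 | step 17 | 8-lithio analogue of 11 | C=CCO[C@@H]1Cc2c(OCc5ccccc5)cc(OCc5ccccc5)c([Li])c2O[C@@H]1c1ccc(OCc5ccccc5)c(OCc5ccccc5)c1
F5 | step 17 | dimeric tertiary carbinol | C=CCO[C@@H]1Cc2c(OCc5ccccc5)cc(OCc5ccccc5)c([C@@]3(O)c4c(OCc5ccccc5)cc(OCc5ccccc5)cc4O[C@H](c4ccc(OCc5ccccc5)c(OCc5ccccc5)c4)[C@@H]3OCc5ccccc5)c2O[C@@H]1c1ccc(OCc5ccccc5)c(OCc5ccccc5)c1
F6 | step 17 | penta-O-benzylepicatechin-(4α→8)-3-O-allyl-tetra-O-benzylepicatechin | C=CCO[C@@H]1Cc2c(OCc5ccccc5)cc(OCc5ccccc5)c([C@@H]3c4c(OCc5ccccc5)cc(OCc5ccccc5)cc4O[C@H](c4ccc(OCc5ccccc5)c(OCc5ccccc5)c4)[C@@H]3OCc5ccccc5)c2O[C@@H]1c1ccc(OCc5ccccc5)c(OCc5ccccc5)c1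
F7 | step 17 | 4β-(2-ethoxyethoxy) derivative of F6 (lower unit) | C=CCO[C@@H]1[C@@H](OCCOCC)c2c(OCc5ccccc5)cc(OCc5ccccc5)c([C@@H]3c4c(OCc5ccccc5)cc(OCc5ccccc5)cc4O[C@H](c4ccc(OCc5ccccc5)c(OCc5ccccc5)c4)[C@@H]3OCc5ccccc5)c2O[C@@H]1c1ccc(OCc5ccccc5)c(OCc5ccccc5)c1
F8 | step 17 | seco trimer | C=CCO[C@@H]1[C@@H](c7c(OCc5ccccc5)cc(OCc5ccccc5)c(C[C@@H](OCC=C)[C@H](O)c6ccc(OCc5ccccc5)c(OCc5ccccc5)c6)c7F)c2c(OCc5ccccc5)cc(OCc5ccccc5)c([C@@H]3c4c(OCc5ccccc5)cc(OCc5ccccc5)cc4O[C@H](c4ccc(OCc5ccccc5)c(OCc5ccccc5)c4)[C@@H]3OCc5ccccc5)c2O[C@@H]1c1ccc(OCc5ccccc5)c(OCc5ccccc5)c1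
F9 | step 17 | potassium alkoxide of F8 | C=CCO[C@@H]1[C@@H](c7c(OCc5ccccc5)cc(OCc5ccccc5)c(C[C@@H](OCC=C)[C@H]([O-])c6ccc(OCc5ccccc5)c(OCc5ccccc5)c6)c7F)c2c(OCc5ccccc5)cc(OCc5ccccc5)c([C@@H]3c4c(OCc5ccccc5)cc(OCc5ccccc5)cc4O[C@H](c4ccc(OCc5ccccc5)c(OCc5ccccc5)c4)[C@@H]3OCc5ccccc5)c2O[C@@H]1c1ccc(OCc5ccccc5)c(OCc5ccccc5)c1.[K+]
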